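**Retrosynthetic overview**
1. 15 ⇒ 14: the 5-OH and 7-OH are carried as benzyl ethers and freed last by hydrogenolysis, so the four methyl ethers are never at risk.
2. 14 ⇒ 12: ring C (the pyranone) comes from O1–C2 closure and dehydrogenation of a 2'-hydroxychalcone.
3. 12 ⇒ 9 + 10: the Cα–Cβ bond is made by a Claisen–Schmidt aldol condensation of A-ring methyl ketone 9 with 2,4,5-trimethoxybenzaldehyde 10.
4. 9 ⇒ 7 ⇒ 5 ⇒ 1: ortho C-acetylation of the mirror-symmetric phenol 7 can give only one regioisomer, which fixes 6-OMe rather than 8-OMe. The OH of 7 comes from Baeyer–Villiger oxidation of aldehyde 5, which is made from methyl gallate 1.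
5. Ring order: rings A and B are bought as benzene rings. Ring C is the only ring built, in step 8.

Assumption: tabularin has no stereocentre or other stereogenic element, so there is no enantiomer to choose. The route delivers the single achiral compound, and the sp3 centres in 11 and 13 are racemic and are destroyed again.

**Step 1**
Reactants: 1 methyl gallate (methyl 3,4,5-trihydroxybenzoate)
Product: 2 methyl 3,5-dihydroxy-4-methoxybenzoate
Conditions: MeI (1.05 equiv), KHCO3 (1.5 equiv), DMF, N2, rt → 40 °C
Reagents that add atoms: iodomethane, CI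
Why: In this Williamson-type O-alkylation the weak base ionises only the 4-OH, which is para to the ester and the most acidic phenol, so one equivalent of MeI gives mainly the 4-methyl ether.

**Step 2**
Reactants: 2 methyl 3,5-dihydroxy-4-methoxybenzoate
Product: 3 methyl 3,5-bis(benzyloxy)-4-methoxybenzoate
Conditions: BnBr (2.4 equiv), K2CO3 (3 equiv), DMF, 60 °C
Reagents that add atoms: benzyl bromide, BrCc1ccccc1
Why: This Williamson ether synthesis caps the two remaining equivalent phenols, and the ester and the methyl ether are inert to K2CO3/DMF.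

**Step 3**
Reactants: 3 methyl 3,5-bis(benzyloxy)-4-methoxybenzoate
Product: 4 [3,5-bis(benzyloxy)-4-methoxyphenyl]methanol
Conditions: LiAlH4 (1.2 equiv), THF, 0 °C → rt; Fieser work-up
Reagents that add atoms: none
Why: Hydride reduction takes the ester to the primary benzylic alcohol and leaves the aryl benzyl and methyl ethers untouched.

**Step 4**
Reactants: 4 [3,5-bis(benzyloxy)-4-methoxyphenyl]methanol
Product: 5 3,5-bis(benzyloxy)-4-methoxybenzaldehyde
Conditions: activated MnO2 (10 equiv), CH2Cl2, rt
Reagents that add atoms: none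
Why: Heterogeneous MnO2 oxidation of a benzylic alcohol stops cleanly at the aldehyde and tolerates the ethers.

**Step 5**
Reactants: 5 3,5-bis(benzyloxy)-4-methoxybenzaldehyde
Product: 7 3,5-bis(benzyloxy)-4-methoxyphenol, via aryl formate 6 (not isolated)
Conditions: mCPBA (1.5 equiv), CH2Cl2, rt → 40 °C; aq Na2SO3/NaHCO3 wash; crude in MeOH–THF, K2CO3 (0.2 equiv), N2, rt; dil. HCl
Reagents that add atoms: mCPBA, O=C(OO)c1cccc(Cl)c1
Why: In this Baeyer–Villiger (Dakin-type) oxidation the electron-rich trialkoxyaryl group migrates in the Criegee adduct in preference to hydrogen, and base-catalysed methanolysis of the resulting formate frees the phenol.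

**Step 6**
Reactants: 7 3,5-bis(benzyloxy)-4-methoxyphenol
Product: 9 1-[2,4-bis(benzyloxy)-6-hydroxy-3-methoxyphenyl]ethan-1-one, via aryl acetate 8 (not isolated)
Conditions: Ac2O (1.3 equiv), BF3·OEt2 (3 equiv), CH2Cl2, 0 → 40 °C; aq NaOAc quench
Reagents that add atoms: acetic anhydride, CC(=O)OC(C)=O
Why: In this O-acetylation followed by Fries/Friedel–Crafts C-acylation the two open ring positions are equivalent by symmetry and phloroglucinol-like in activation (ortho to OH, ortho and para to OBn), so acetyl transfer runs at or below 40 °C, where aryl benzyl ethers tolerate BF3, and only one regioisomer can form.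

**Step 7 (key C–C bond)**
Reactants: 9 1-[2,4-bis(benzyloxy)-6-hydroxy-3-methoxyphenyl]ethan-1-one; 10 2,4,5-trimethoxybenzaldehyde
Product: 12 (E)-1-[2,4-bis(benzyloxy)-6-hydroxy-3-methoxyphenyl]-3-(2,4,5-trimethoxyphenyl)prop-2-en-1-one, via aldol adduct 11 (not isolated)
Conditions: KOH (10 equiv, 50% aq), EtOH–THF, rt, 48 h; 1 M HCl to pH 4
Reagents that add atoms: none
Why: In this Claisen–Schmidt crossed aldol condensation the methyl ketone is the only enolisable partner and the aldehyde the only good electrophile, and E1cB loss of water from racemic aldol 11 removes its carbinol centre and gives the conjugated E-enone only.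

**Step 8**
Reactants: 12 (E)-2'-hydroxychalcone from step 7
Product: 14 5,7-bis(benzyloxy)-6-methoxy-2-(2,4,5-trimethoxyphenyl)-4H-chromen-4-one, via flavanone 13 (not isolated)
Conditions: I2 (0.1 equiv), DMSO, 125 °C, 3 h; aq Na2S2O3
Reagents that add atoms: none
Why: In this iodine-catalysed oxidative cyclisation the only free phenol closes by oxa-Michael addition to racemic flavanone 13, which is dehydrogenated with DMSO as terminal oxidant, so the C2 centre disappears and the benzylated 6'-oxygen rules out the 8-methoxy isomer.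

**Step 9**
Reactants: 14 5,7-bis(benzyloxy)-6-methoxy-2-(2,4,5-trimethoxyphenyl)-4H-chromen-4-one
Product: 15 tabularin (5,7-dihydroxy-6-methoxy-2-(2,4,5-trimethoxyphenyl)-4H-chromen-4-one)
Conditions: H2 (1 atm), 10% Pd/C, THF–MeOH, rt, stopped after 2 equiv H2
Reagents that add atoms: none
Why: Catalytic hydrogenolysis cleaves only the two benzylic C–O bonds, while the aryl methyl ethers and the vinylogous-ester C2=C3 bond of the flavone survive at 1 atm.

**Compound list**
1 | methyl gallate | COC(=O)c1cc(O)c(O)c(O)c1 | starting material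
2 | methyl 3,5-dihydroxy-4-methoxybenzoate | COC(=O)c1cc(O)c(OC)c(O)c1 | intermediate
3 | methyl 3,5-bis(benzyloxy)-4-methoxybenzoate | COC(=O)c1cc(OCc2ccccc2)c(OC)c(OCc2ccccc2)c1 | intermediate
4 | [3,5-bis(benzyloxy)-4-methoxyphenyl]methanol | OCc1cc(OCc2ccccc2)c(OC)c(OCc2ccccc2)c1 | intermediate
5 | 3,5-bis(benzyloxy)-4-methoxybenzaldehyde | O=Cc1cc(OCc2ccccc2)c(OC)c(OCc2ccccc2)c1 | intermediate
6 | 3,5-bis(benzyloxy)-4-methoxyphenyl formate (not isolated) | O=COc1cc(OCc2ccccc2)c(OC)c(OCc2ccccc2)c1 | intermediate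
7 | 3,5-bis(benzyloxy)-4-methoxyphenol | Oc1cc(OCc2ccccc2)c(OC)c(OCc2ccccc2)c1 | intermediate
8 | 3,5-bis(benzyloxy)-4-methoxyphenyl acetate (not isolated) | CC(=O)Oc1cc(OCc2ccccc2)c(OC)c(OCc2ccccc2)c1 | intermediate
9 | 1-[2,4-bis(benzyloxy)-6-hydroxy-3-methoxyphenyl]ethan-1-one | CC(=O)c1c(O)cc(OCc2ccccc2)c(OC)c1OCc1ccccc1 | intermediate
10 | 2,4,5-trimethoxybenzaldehyde | COc1cc(OC)c(C=O)cc1OC | starting material
11 | 1-[2,4-bis(benzyloxy)-6-hydroxy-3-methoxyphenyl]-3-hydroxy-3-(2,4,5-trimethoxyphenyl)propan-1-one (racemic, not isolated) | COc1cc(OC)c(C(O)CC(=O)c2c(O)cc(OCc3ccccc3)c(OC)c2OCc2ccccc2)cc1OC | intermediate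
12 | (E)-1-[2,4-bis(benzyloxy)-6-hydroxy-3-methoxyphenyl]-3-(2,4,5-trimethoxyphenyl)prop-2-en-1-one | COc1cc(OC)c(/C=C/C(=O)c2c(O)cc(OCc3ccccc3)c(OC)c2OCc2ccccc2)cc1OC | intermediate
13 | 5,7-bis(benzyloxy)-6-methoxy-2-(2,4,5-trimethoxyphenyl)chroman-4-one (racemic, not isolated) | COc1cc(OC)c(C2CC(=O)c3c(OCc4ccccc4)c(OC)c(OCc4ccccc4)cc3O2)cc1OC | intermediate
14 | 5,7-bis(benzyloxy)-6-methoxy-2-(2,4,5-trimethoxyphenyl)-4H-chromen-4-one | COc1cc(OC)c(-c2cc(=O)c3c(OCc4ccccc4)c(OC)c(OCc4ccccc4)cc3o2)cc1OC | intermediate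
15 | tabularin | COc1cc(OC)c(-c2cc(=O)c3c(O)c(OC)c(O)cc3o2)cc1OC | target

**Totals:** 9 steps. The longest linear sequence is 9 steps (1 → 15), and 10 is bought.

**Steps most likely to fail**

Step 6. The Lewis acid could cleave or migrate a benzyl group on this very electron-rich ring. The fallback sets out from 7 and comes back at 9, and it uses no Lewis acid. Compound 7 is iodinated with NIS (MeCN, 0 °C) at one of its two equivalent ortho positions to give 3,5-bis(benzyloxy)-2-iodo-4-methoxyphenol F3. Stille coupling of this with tributyl(1-ethoxyvinyl)stannane (PdCl2(PPh3)2, dioxane, 100 °C) gives 3,5-bis(benzyloxy)-2-(1-ethoxyethenyl)-4-methoxyphenol F4. The enol ether is then hydrolysed with 1 M HCl in THF at rt to 9.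

Step 8. Hot I2/DMSO may partly remove the 5-O-benzyl group or iodinate C8 or the B ring. Any 5-OH product still converges in step 9, but iodinated material is lost. The fallback sets out from 9, replaces steps 7 and 8, and comes back at 14 without any oxidant. Commercial 2,4,5-trimethoxybenzoic acid is converted with (COCl)2 and cat. DMF into 2,4,5-trimethoxybenzoyl chloride F5. The lithium dianion of 9 (LiHMDS, 3.5 equiv, THF, −78 °C) is C-acylated by this chloride in an intermolecular Claisen-type condensation. This gives 1-[2,4-bis(benzyloxy)-6-hydroxy-3-methoxyphenyl]-3-(2,4,5-trimethoxyphenyl)propane-1,3-dione F6. Cyclodehydration with NaOAc in refluxing AcOH then gives 14.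

Step 1. Mono-methylation of a free triol gives some di- and tri-methylated material and unreacted 1, so yield and separation may be poor. The fallback sets out from 1 and comes back at 2, and it differentiates the oxygens by protecting groups instead. Compound 1 is peracetylated (Ac2O, pyridine) to methyl 3,4,5-triacetoxybenzoate F1. Heating this with MeI and dry K2CO3 in acetone cleaves only the 4-acetate, because its phenoxide, para to the ester, is the best leaving group. The phenoxide is trapped in situ to give methyl 3,5-diacetoxy-4-methoxybenzoate F2, and K2CO3-catalysed methanolysis then gives 2.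

**Further compounds**
F1 | step 1 | methyl 3,4,5-triacetoxybenzoate | COC(=O)c1cc(OC(C)=O)c(OC(C)=O)c(OC(C)=O)c1
F2 | step 1 | methyl 3,5-diacetoxy-4-methoxybenzoate | COC(=O)c1cc(OC(C)=O)c(OC)c(OC(C)=O)c1
F3 | step 6 | 3,5-bis(benzyloxy)-2-iodo-4-methoxyphenol | Oc1cc(OCc2ccccc2)c(OC)c(OCc2ccccc2)c1I
F4 | step 6 | 3,5-bis(benzyloxy)-2-(1-ethoxyethenyl)-4-methoxyphenol | C=C(OCC)c1c(O)cc(OCc2ccccc2)c(OC)c1OCc1ccccc1
F5 | step 8 | 2,4,5-trimethoxybenzoyl chloride | COc1cc(OC)c(C(=O)Cl)cc1OC
F6 | step 8 | 1-[2,4-bis(benzyloxy)-6-hydroxy-3-methoxyphenyl]-3-(2,4,5-trimethoxyphenyl)propane-1,3-dione | COc1cc(OC)c(C(=O)CC(=O)c2c(O)cc(OCc3ccccc3)c(OC)c2OCc2ccccc2)cc1OC
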